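The readings come from a simulation with made-up constants, and the scatter is random.

- Beta and eta were the two runs I had for this flask, and both ran nearly straight once under way.

| setting | beta | eta | flask |
|---|---|---|---|
| starting material | 0.10 M | 0.10 M | 0.10 M |
| solid second substrate | 0.90 equiv | 0.90 equiv | 0.900 equiv |
| enzyme | 6.0 × 10⁻⁴ mol% | 0.0024 mol% | 0.0012 mol% |
| remark | run made earlier | run made earlier |  |

| run | time / h | product / % | starting material / % |
|---|---|---|---|
| beta | 0.667 | 8.1 | 91.7 |
| beta | 1.33 | 19.1 | 80.8 |
| beta | 2.00 | 31.0 | 69.1 |
| beta | 2.50 | 39.4 | 60.5 |
| beta | 3.00 | 48.0 | 51.6 |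
| beta | 4.00 | 64.0 | 35.9 |
| eta | 0.250 | 4.4 | 96.3 |
| eta | 0.500 | 8.1 | 91.7 |
| eta | 0.833 | 14.5 | 86.3 |
| eta | 1.33 | 23.3 | 77.1 |
| eta | 2.00 | 35.2 | 64.8 |
| eta | 4.00 | 70.8 | 28.5 |

(scatter of a reading: 0.3 percentage points)

* factor on the rate of making product when 30% of the starting material are converted if enzyme is charged twice over
* factor on the rate when 30% of the starting material are converted if enzyme is charged at 1.2 × 10⁻⁴ mol% instead

- solid, in amounts per volume of the solution: solid second substrate
- the numbers in the tables scatter with a standard deviation of 0.3 percentage points
- what may be going on: second substrate + starting complex <-> ternary complex; starting material + enzyme <-> starting complex; ternary complex -> enzyme + product; solid second substrate <-> second substrate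
- at the start none of the solid second substrate is in solution

- I took eta's slope from its last two readings, 0.178 h⁻¹ of the charge, and beta's after its lag, 0.165 h⁻¹.
- With 4.00 times the enzyme, the slope I read grew just 1.08-fold, less than the enzyme did, so I treated dissolving as the rate-limiting step.
- I therefore wrote rate = ceiling × loading/(loading + knee). The knee is the loading, as a fraction of this flask's, at which the rate stands at half the ceiling: 0.0539.
- For this flask, that gave me 1.03 for doubling and 0.685 for the lower loading.
- The weak link was the small gap between the slopes. Moving it by its scatter, 0.00300 h⁻¹, took the knee to between 0.0412 and 0.0668, and my second factor to between 0.640 and 0.737.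
- The forecast said 1.015 and 0.75, holding that “dissolution of the solid limits the rate”; its first factor stood below mine and its second above mine.
- The flask gave 1.02 and 0.705, so the forecast held within its margins. A factor under 0.640 in a run at 1.2 × 10⁻⁴ mol% would have stood below my range and called for a knee larger than 0.0668.

    second substrate + starting complex ⇌ ternary complex (K = 18.0 M⁻¹, k = 18000 M⁻¹ s⁻¹)
    starting material + enzyme ⇌ starting complex (K = 21.0 M⁻¹, k = 21000 M⁻¹ s⁻¹)
    ternary complex → enzyme + product (k = 7.90 × 10⁵ h⁻¹)
    solid second substrate ⇌ second substrate, rate k4*(cs4 - [second substrate]) while solid is left; crystals form when [second substrate] > cs4 (solubility = 0.0740 M, k = 0.250 h⁻¹)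

- In the flask at 3.00 h, second substrate was made 1.02 times as fast as it was used, each step taken net, and its level of 0.00253 M stood far below the solubility of 0.074 M, with 40.1% of the solid's charge left. My knee puts this flask at 0.949 of the ceiling and a run at the other loading at 0.650, and in that run ternary complex held 13.2% of the catalyst at 30% conversion.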